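**Retrosynthetic overview**

- Target ⇒ phenol desilylation, Z-selective alkyne semihydrogenation, ring dehydrogenation and enolate C-alkylation ⇒ a 3,4-dimethoxy-4-(3-phenylpropargyl)cyclohexenone plus a 2-(bromomethyl)-3-phenylbenzofuran.
- The quaternary C(OMe)(CH2C≡CPh) carbon ⇒ spiro-epoxide (acetylide opening, O-methylation) ⇒ 1,2-diol ⇒ spiro-dioxolanone cycloadduct.
- Key disconnection: Diels–Alder reaction of (S)-2-tert-butyl-5-methylene-1,3-dioxolan-4-one with a 1,1-dimethoxy-3-silyloxybutadiene. It forms the six-membered ring, places the ring methoxy group next to the quaternary carbon, and sets the stereocentre; (S)-lactic acid is the only source of chirality.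
- Benzofuran ⇒ α-aryloxy ketone (cyclodehydration) ⇒ 4-(benzyloxy)-3-methoxyphenol + 2-bromopropiophenone.
- Ring order: dioxolanone (temporary) → cyclohexene ring (cycloaddition) → benzofuran (separate fragment) → cross-conjugated dienone by late dehydrogenation.

Assumption: the target is (4R) with a (Z)-olefin as read from the SMILES; reagents without a number are ordinary catalogue chemicals.

**Route**

Step 1
Reactants: 1 (S)-lactic acid
Product: 2 (2S,5S)-2-tert-butyl-5-methyl-1,3-dioxolan-4-one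
Conditions: pivalaldehyde, TsOH·H2O (cat.), H2SO4 (cat.), pentane, reflux, Dean–Stark; crystallise at −78 °C
Reagents that add atoms: pivalaldehyde (2,2-dimethylpropanal), CC(C)(C)C=O
Why: Acid-catalysed acetalisation gives the cis dioxolanone as the favoured, crystallisable isomer, so the lactate stereocentre sets the acetal carbon (self-regeneration of stereocentres).

Step 2
Reactants: 2 (2S,5S)-2-tert-butyl-5-methyl-1,3-dioxolan-4-one
Product: 4 (2S)-2-tert-butyl-5-methylidene-1,3-dioxolan-4-one, via tertiary bromide 3 (not isolated)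
Conditions: NBS, AIBN (cat.), CCl4, reflux; then Et3N, Et2O, 0 °C → rt
Reagents that add atoms: none
Why: Wohl–Ziegler radical bromination at the captodative C5–H and E2 dehydrobromination give the α-oxy acrylate, while the acetal carbon keeps the stereochemical information.

Step 3
Reactants: 5 1,1-dimethoxyethene; 6 acetyl chloride
Product: 7 4,4-dimethoxybut-3-en-2-one
Conditions: pyridine, Et2O, 0 °C → rt
Reagents that add atoms: none
Why: C-acylation of the nucleophilic ketene acetal by the N-acylpyridinium salt, then loss of a proton, gives the acylketene acetal.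

Step 4
Reactants: 7 4,4-dimethoxybut-3-en-2-one
Product: 8 tert-butyl[(4,4-dimethoxybuta-1,3-dien-2-yl)oxy]dimethylsilane
Conditions: TBSOTf, Et3N, Et2O, 0 °C
Reagents that add atoms: tert-butyldimethylsilyl trifluoromethanesulfonate, CC(C)(C)[Si](C)(C)OS(=O)(=O)C(F)(F)F
Why: Soft enolisation and O-silylation of the methyl ketone (the only enolisable side) give the electron-rich 2-silyloxy diene.

Step 5
Reactants: 4 (2S)-2-tert-butyl-5-methylidene-1,3-dioxolan-4-one; 8 tert-butyl[(4,4-dimethoxybuta-1,3-dien-2-yl)oxy]dimethylsilane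
Product: 9 (2S,5R)-2-tert-butyl-8-[(tert-butyldimethylsilyl)oxy]-6,6-dimethoxy-1,3-dioxaspiro[4.5]dec-7-en-4-one
Conditions: toluene, 90 °C, sealed tube, 2,6-di-tert-butyl-4-methylphenol (cat.), 24 h
Reagents that add atoms: none
Why: Diels–Alder cycloaddition in which the silyl-enol-ether terminus bonds to the methylene carbon and the ketene-acetal terminus to the α-oxy carbon, the diene adding anti to the tert-butyl group, which sets the spiro carbon (the later 4R centre).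

Step 6
Reactants: 9 (2S,5R)-2-tert-butyl-8-[(tert-butyldimethylsilyl)oxy]-6,6-dimethoxy-1,3-dioxaspiro[4.5]dec-7-en-4-one
Product: 10 (1S)-4-[(tert-butyldimethylsilyl)oxy]-1-(hydroxymethyl)-2,2-dimethoxycyclohex-3-en-1-ol
Conditions: LiAlH4, Et2O, 0 °C; then H2O, 15% aq. NaOH
Reagents that add atoms: none
Why: Hydride reduction of the acylal lactone gives the 1,2-diol and releases the pivalaldehyde unit as neopentyl alcohol, while the silyl enol ether and ketal (the masked methoxy-enone) survive and the quaternary carbon is untouched.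

Step 7
Reactants: 10 (1S)-4-[(tert-butyldimethylsilyl)oxy]-1-(hydroxymethyl)-2,2-dimethoxycyclohex-3-en-1-ol
Product: 12 tert-butyl{[(3S)-4,4-dimethoxy-1-oxaspiro[2.5]oct-5-en-6-yl]oxy}dimethylsilane, via primary tosylate 11 (not isolated)
Conditions: TsCl, Et3N, DMAP (cat.), CH2Cl2, 0 °C; then NaH, THF, 0 °C → rt
Reagents that add atoms: none
Why: Selective sulfonylation of the primary hydroxyl and intramolecular Williamson displacement by the tertiary alkoxide close the spiro-epoxide with retention at the quaternary carbon.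

Step 8
Reactants: 12 tert-butyl{[(3S)-4,4-dimethoxy-1-oxaspiro[2.5]oct-5-en-6-yl]oxy}dimethylsilane; 13 ethynylbenzene
Product: 15 tert-butyl{[(4S)-3,3,4-trimethoxy-4-(3-phenylprop-2-yn-1-yl)cyclohex-1-en-1-yl]oxy}dimethylsilane, via lithium alkoxide 14 (not isolated)
Conditions: 13, n-BuLi, THF, −78 °C; then 12, DMPU, −78 → 45 °C; then MeI, 0 °C → rt
Reagents that add atoms: iodomethane, CI
Why: SN2 opening of the epoxide at its CH2 terminus by lithium phenylacetylide gives the homopropargylic tertiary alkoxide, which is O-methylated in the same flask (Williamson) without touching the stereocentre.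

Step 9
Reactants: 15 tert-butyl{[(4S)-3,3,4-trimethoxy-4-(3-phenylprop-2-yn-1-yl)cyclohex-1-en-1-yl]oxy}dimethylsilane
Product: 16 (4S)-3,4-dimethoxy-4-(3-phenylprop-2-yn-1-yl)cyclohex-2-en-1-one
Conditions: NaOMe (0.2 equiv), MeOH, 0 °C → rt
Reagents that add atoms: none
Why: Methoxide cleaves the silyl enol ether and the resulting enolate expels methoxide from the neighbouring ketal (E1cB), so catalytic base unmasks the 3-methoxy enone with the methoxy group on the carbon next to the quaternary centre.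

Step 10
Reactants: 17 4-(benzyloxy)-3-methoxyphenol; 18 2-bromo-1-phenylpropan-1-one
Product: 19 2-[4-(benzyloxy)-3-methoxyphenoxy]-1-phenylpropan-1-one (racemic)
Conditions: K2CO3, acetone, reflux
Reagents that add atoms: none
Why: Williamson O-alkylation of the phenoxide by the carbonyl-activated secondary bromide (SN2).

Step 11
Reactants: 19 2-[4-(benzyloxy)-3-methoxyphenoxy]-1-phenylpropan-1-one
Product: 20 6-methoxy-2-methyl-3-phenyl-1-benzofuran-5-ol
Conditions: BCl3 (3 equiv), CH2Cl2, −78 → 0 °C; then H2O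
Reagents that add atoms: none
Why: Lewis-acid cyclodehydration (intramolecular Friedel–Crafts-type attack para to the methoxy group, then aromatisation) forms the 3-phenylbenzofuran, and BCl3 cleaves the benzyl ether in the same operation.

Step 12
Reactants: 20 6-methoxy-2-methyl-3-phenyl-1-benzofuran-5-ol
Product: 21 tert-butyl[(6-methoxy-2-methyl-3-phenyl-1-benzofuran-5-yl)oxy]dimethylsilane
Conditions: TBSCl, imidazole, DMF, rt
Reagents that add atoms: tert-butyldimethylsilyl chloride, CC(C)(C)[Si](C)(C)Cl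
Why: Imidazole-promoted O-silylation gives a phenol ether that is stable to amide bases and removable with fluoride.

Step 13
Reactants: 21 tert-butyl[(6-methoxy-2-methyl-3-phenyl-1-benzofuran-5-yl)oxy]dimethylsilane
Product: 22 {[2-(bromomethyl)-6-methoxy-3-phenyl-1-benzofuran-5-yl]oxy}(tert-butyl)dimethylsilane
Conditions: NBS, AIBN (cat.), PhCF3, 80 °C
Reagents that add atoms: N-bromosuccinimide, O=C1CCC(=O)N1Br
Why: Wohl–Ziegler bromination at the 2-methyl group, whose radical is stabilised by the furan ring (position 3 is blocked by phenyl).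

Step 14
Reactants: 16 (4S)-3,4-dimethoxy-4-(3-phenylprop-2-yn-1-yl)cyclohex-2-en-1-one; 22 {[2-(bromomethyl)-6-methoxy-3-phenyl-1-benzofuran-5-yl]oxy}(tert-butyl)dimethylsilane
Product: 24 (4S)-6-({5-[(tert-butyldimethylsilyl)oxy]-6-methoxy-3-phenyl-1-benzofuran-2-yl}methyl)-3,4-dimethoxy-4-(3-phenylprop-2-yn-1-yl)cyclohex-2-en-1-one (C6 epimers), via lithium enolate 23 (not isolated)
Conditions: LiN(i-Pr)2, THF, −78 °C; then 22, −78 → −30 °C
Reagents that add atoms: none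
Why: Stork–Danheiser-type kinetic enolate alkylation, in which C6 is the only enolisable position because C4 is quaternary; the new C6 centre is irrelevant because the next step removes it.

Step 15
Reactants: 24 (4S)-6-({5-[(tert-butyldimethylsilyl)oxy]-6-methoxy-3-phenyl-1-benzofuran-2-yl}methyl)-3,4-dimethoxy-4-(3-phenylprop-2-yn-1-yl)cyclohex-2-en-1-one
Product: 28 (4R)-2-({5-[(tert-butyldimethylsilyl)oxy]-6-methoxy-3-phenyl-1-benzofuran-2-yl}methyl)-4,5-dimethoxy-4-(3-phenylprop-2-yn-1-yl)cyclohexa-2,5-dien-1-one, via lithium enolate 25 (not isolated), via selenide 26 (not isolated), via selenoxide 27 (not isolated)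
Conditions: LiN(i-Pr)2, THF, −78 °C; PhSeBr; then 30% H2O2, pyridine, CH2Cl2, 0 °C → rt
Reagents that add atoms: none
Why: Enolate α-selenenylation and selenoxide syn-elimination (Reich) into the ring give the cross-conjugated dienone, which cannot aromatise because C4 is quaternary (the descriptor changes to R only through CIP priorities).

Step 16
Reactants: 28 (4R)-2-({5-[(tert-butyldimethylsilyl)oxy]-6-methoxy-3-phenyl-1-benzofuran-2-yl}methyl)-4,5-dimethoxy-4-(3-phenylprop-2-yn-1-yl)cyclohexa-2,5-dien-1-one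
Product: 29 (4R)-2-({5-[(tert-butyldimethylsilyl)oxy]-6-methoxy-3-phenyl-1-benzofuran-2-yl}methyl)-4,5-dimethoxy-4-[(2Z)-3-phenylprop-2-en-1-yl]cyclohexa-2,5-dien-1-one
Conditions: H2 (1 atm), Pd/CaCO3 poisoned with Pb(OAc)2, quinoline, EtOAc, rt
Reagents that add atoms: none
Why: Semihydrogenation of the alkyne by syn addition of H2 on poisoned palladium gives the Z-olefin, while the hindered, electron-poor dienone double bonds are not reduced.

Step 17
Reactants: 29 (4R)-2-({5-[(tert-butyldimethylsilyl)oxy]-6-methoxy-3-phenyl-1-benzofuran-2-yl}methyl)-4,5-dimethoxy-4-[(2Z)-3-phenylprop-2-en-1-yl]cyclohexa-2,5-dien-1-one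
Product: 30 (4R)-2-[(5-hydroxy-6-methoxy-3-phenyl-1-benzofuran-2-yl)methyl]-4,5-dimethoxy-4-[(2Z)-3-phenylprop-2-en-1-yl]cyclohexa-2,5-dien-1-one (target)
Conditions: Bu4NF, AcOH, THF, 0 °C
Reagents that add atoms: none
Why: Buffered fluoride desilylation frees the phenol without affecting the dienone, the tertiary methyl ether or the Z-olefin.

**Compound list**

1 | (S)-lactic acid | C[C@H](O)C(=O)O | starting material
2 | (2S,5S)-2-tert-butyl-5-methyl-1,3-dioxolan-4-one | C[C@@H]1O[C@H](C(C)(C)C)OC1=O | intermediate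
3 | (2R,5R)-5-bromo-2-tert-butyl-5-methyl-1,3-dioxolan-4-one (Br trans to tert-butyl) | C[C@]1(Br)O[C@H](C(C)(C)C)OC1=O | intermediate
4 | (2S)-2-tert-butyl-5-methylidene-1,3-dioxolan-4-one | C=C1O[C@H](C(C)(C)C)OC1=O | intermediate
5 | 1,1-dimethoxyethene | C=C(OC)OC | starting material
6 | acetyl chloride | CC(=O)Cl | starting material
7 | 4,4-dimethoxybut-3-en-2-one | CC(=O)C=C(OC)OC | intermediate
8 | tert-butyl[(4,4-dimethoxybuta-1,3-dien-2-yl)oxy]dimethylsilane | C=C(O[Si](C)(C)C(C)(C)C)C=C(OC)OC | intermediate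
9 | (2S,5R)-2-tert-butyl-8-[(tert-butyldimethylsilyl)oxy]-6,6-dimethoxy-1,3-dioxaspiro[4.5]dec-7-en-4-one | CC(C)(C)[C@@H]1OC(=O)[C@@]2(O1)CCC(O[Si](C)(C)C(C)(C)C)=CC2(OC)OC | intermediate
10 | (1S)-4-[(tert-butyldimethylsilyl)oxy]-1-(hydroxymethyl)-2,2-dimethoxycyclohex-3-en-1-ol | OC[C@@]1(O)CCC(O[Si](C)(C)C(C)(C)C)=CC1(OC)OC | intermediate
11 | [(1S)-4-[(tert-butyldimethylsilyl)oxy]-1-hydroxy-2,2-dimethoxycyclohex-3-en-1-yl]methyl 4-methylbenzenesulfonate | Cc1ccc(cc1)S(=O)(=O)OC[C@@]1(O)CCC(O[Si](C)(C)C(C)(C)C)=CC1(OC)OC | intermediate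
12 | tert-butyl{[(3S)-4,4-dimethoxy-1-oxaspiro[2.5]oct-5-en-6-yl]oxy}dimethylsilane | C1O[C@@]12CCC(O[Si](C)(C)C(C)(C)C)=CC2(OC)OC | intermediate
13 | ethynylbenzene (phenylacetylene) | C#Cc1ccccc1 | starting material
14 | lithium (1S)-4-[(tert-butyldimethylsilyl)oxy]-2,2-dimethoxy-1-(3-phenylprop-2-yn-1-yl)cyclohex-3-en-1-olate | [Li+].[O-][C@]1(CC#Cc2ccccc2)CCC(O[Si](C)(C)C(C)(C)C)=CC1(OC)OC | intermediate
15 | tert-butyl{[(4S)-3,3,4-trimethoxy-4-(3-phenylprop-2-yn-1-yl)cyclohex-1-en-1-yl]oxy}dimethylsilane | CO[C@]1(CC#Cc2ccccc2)CCC(O[Si](C)(C)C(C)(C)C)=CC1(OC)OC | intermediate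
16 | (4S)-3,4-dimethoxy-4-(3-phenylprop-2-yn-1-yl)cyclohex-2-en-1-one | CO[C@]1(CC#Cc2ccccc2)CCC(=O)C=C1OC | intermediate
17 | 4-(benzyloxy)-3-methoxyphenol | COc1cc(O)ccc1OCc1ccccc1 | starting material
18 | 2-bromo-1-phenylpropan-1-one (racemic) | CC(Br)C(=O)c1ccccc1 | starting material
19 | 2-[4-(benzyloxy)-3-methoxyphenoxy]-1-phenylpropan-1-one (racemic) | CC(Oc1ccc(OCc2ccccc2)c(OC)c1)C(=O)c1ccccc1 | intermediate
20 | 6-methoxy-2-methyl-3-phenyl-1-benzofuran-5-ol | Cc1oc2cc(OC)c(O)cc2c1-c1ccccc1 | intermediate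
21 | tert-butyl[(6-methoxy-2-methyl-3-phenyl-1-benzofuran-5-yl)oxy]dimethylsilane | Cc1oc2cc(OC)c(O[Si](C)(C)C(C)(C)C)cc2c1-c1ccccc1 | intermediate
22 | {[2-(bromomethyl)-6-methoxy-3-phenyl-1-benzofuran-5-yl]oxy}(tert-butyl)dimethylsilane | BrCc1oc2cc(OC)c(O[Si](C)(C)C(C)(C)C)cc2c1-c1ccccc1 | intermediate
23 | lithium (4S)-4,5-dimethoxy-4-(3-phenylprop-2-yn-1-yl)cyclohexa-1,5-dien-1-olate | [Li+].CO[C@]1(CC#Cc2ccccc2)CC=C([O-])C=C1OC | intermediate
24 | (4S)-6-({5-[(tert-butyldimethylsilyl)oxy]-6-methoxy-3-phenyl-1-benzofuran-2-yl}methyl)-3,4-dimethoxy-4-(3-phenylprop-2-yn-1-yl)cyclohex-2-en-1-one (C6 epimers) | CO[C@]1(CC#Cc2ccccc2)CC(Cc2oc3cc(OC)c(O[Si](C)(C)C(C)(C)C)cc3c2-c2ccccc2)C(=O)C=C1OC | intermediate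
25 | lithium (4R)-2-({5-[(tert-butyldimethylsilyl)oxy]-6-methoxy-3-phenyl-1-benzofuran-2-yl}methyl)-4,5-dimethoxy-4-(3-phenylprop-2-yn-1-yl)cyclohexa-1,5-dien-1-olate | [Li+].CO[C@]1(CC#Cc2ccccc2)CC(Cc2oc3cc(OC)c(O[Si](C)(C)C(C)(C)C)cc3c2-c2ccccc2)=C([O-])C=C1OC | intermediate
26 | (4R)-6-({5-[(tert-butyldimethylsilyl)oxy]-6-methoxy-3-phenyl-1-benzofuran-2-yl}methyl)-3,4-dimethoxy-6-(phenylselanyl)-4-(3-phenylprop-2-yn-1-yl)cyclohex-2-en-1-one (C6 epimers) | CO[C@]1(CC#Cc2ccccc2)CC(Cc2oc3cc(OC)c(O[Si](C)(C)C(C)(C)C)cc3c2-c2ccccc2)([Se]c2ccccc2)C(=O)C=C1OC | intermediate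
27 | (4R)-6-(benzeneseleninyl)-6-({5-[(tert-butyldimethylsilyl)oxy]-6-methoxy-3-phenyl-1-benzofuran-2-yl}methyl)-3,4-dimethoxy-4-(3-phenylprop-2-yn-1-yl)cyclohex-2-en-1-one (mixture at C6 and Se) | CO[C@]1(CC#Cc2ccccc2)CC(Cc2oc3cc(OC)c(O[Si](C)(C)C(C)(C)C)cc3c2-c2ccccc2)([Se](=O)c2ccccc2)C(=O)C=C1OC | intermediate
28 | (4R)-2-({5-[(tert-butyldimethylsilyl)oxy]-6-methoxy-3-phenyl-1-benzofuran-2-yl}methyl)-4,5-dimethoxy-4-(3-phenylprop-2-yn-1-yl)cyclohexa-2,5-dien-1-one | CO[C@]1(CC#Cc2ccccc2)C=C(Cc2oc3cc(OC)c(O[Si](C)(C)C(C)(C)C)cc3c2-c2ccccc2)C(=O)C=C1OC | intermediate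
29 | (4R)-2-({5-[(tert-butyldimethylsilyl)oxy]-6-methoxy-3-phenyl-1-benzofuran-2-yl}methyl)-4,5-dimethoxy-4-[(2Z)-3-phenylprop-2-en-1-yl]cyclohexa-2,5-dien-1-one | CO[C@]1(C/C=C\c2ccccc2)C=C(Cc2oc3cc(OC)c(O[Si](C)(C)C(C)(C)C)cc3c2-c2ccccc2)C(=O)C=C1OC | intermediate
30 | (4R)-2-[(5-hydroxy-6-methoxy-3-phenyl-1-benzofuran-2-yl)methyl]-4,5-dimethoxy-4-[(2Z)-3-phenylprop-2-en-1-yl]cyclohexa-2,5-dien-1-one | COC1=CC(=O)C(Cc2oc3cc(OC)c(O)cc3c2-c2ccccc2)=C[C@@]1(C/C=C\c1ccccc1)OC | target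

**Step count**

Total: 17 steps, counting diene and benzofuran fragment preparation.
Longest linear sequence: 11 steps (1 → 2 → 4 → 9 → 10 → 12 → 15 → 16 → 24 → 28 → 29 → 30; steps 1, 2, 5, 6, 7, 8, 9, 14, 15, 16, 17).

**Three steps most likely to fail, with fallbacks**

Step 8. The SN2 opening of a 2,2-disubstituted epoxide flanked by a ketal, without Lewis acid, may be slow or give elimination. The fallback sets out from 12 and comes back at 15. Epoxide 12 is opened with the smaller, more nucleophilic LiC≡CH·H2NCH2CH2NH2 in DMSO at rt to give (1S)-4-[(tert-butyldimethylsilyl)oxy]-2,2-dimethoxy-1-(prop-2-yn-1-yl)cyclohex-3-en-1-ol F1. The phenyl group is then attached by Sonogashira coupling with iodobenzene (Pd(PPh3)2Cl2, CuI, Et3N), giving (1S)-4-[(tert-butyldimethylsilyl)oxy]-2,2-dimethoxy-1-(3-phenylprop-2-yn-1-yl)cyclohex-3-en-1-ol F2. NaH/MeI in THF methylates F2 to 15.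

Step 13. NBS may brominate the electron-rich benzo ring instead of the 2-methyl group. The fallback sets out from 17 and comes back at 22; it brings the C2 carbon in at the ester oxidation level, so no radical bromination is needed. Phenol 17 is alkylated with ethyl 2-chloro-3-oxo-3-phenylpropanoate (K2CO3, acetone) to ethyl 2-[4-(benzyloxy)-3-methoxyphenoxy]-3-oxo-3-phenylpropanoate F3. BCl3 cyclodehydration with debenzylation gives ethyl 5-hydroxy-6-methoxy-3-phenyl-1-benzofuran-2-carboxylate F4, and TBSCl/imidazole gives ethyl 5-[(tert-butyldimethylsilyl)oxy]-6-methoxy-3-phenyl-1-benzofuran-2-carboxylate F5. Reduction with i-Bu2AlH gives {5-[(tert-butyldimethylsilyl)oxy]-6-methoxy-3-phenyl-1-benzofuran-2-yl}methanol F6, and CBr4/PPh3 converts F6 into 22.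

Step 15. The selenoxide may eliminate toward the benzylic CH2 and give the exocyclic arylidene enone instead of the ring double bond. The fallback sets out from 16 and comes back at 28; it puts a hydroxyl on the side-chain carbon so that elimination can only go into the ring. Ketone 16 is selenenylated first (LiN(i-Pr)2, PhSeBr) to (4R)-3,4-dimethoxy-6-(phenylselanyl)-4-(3-phenylprop-2-yn-1-yl)cyclohex-2-en-1-one F7. Bromide 22 is oxidised (DMSO, NaHCO3, Kornblum) to 5-[(tert-butyldimethylsilyl)oxy]-6-methoxy-3-phenyl-1-benzofuran-2-carbaldehyde F8. Aldol addition of the lithium enolate of F7 to F8 gives (4R)-6-[{5-[(tert-butyldimethylsilyl)oxy]-6-methoxy-3-phenyl-1-benzofuran-2-yl}(hydroxy)methyl]-3,4-dimethoxy-6-(phenylselanyl)-4-(3-phenylprop-2-yn-1-yl)cyclohex-2-en-1-one F9. Oxidation with H2O2 then eliminates away from the carbinol carbon to (4R)-2-[{5-[(tert-butyldimethylsilyl)oxy]-6-methoxy-3-phenyl-1-benzofuran-2-yl}(hydroxy)methyl]-4,5-dimethoxy-4-(3-phenylprop-2-yn-1-yl)cyclohexa-2,5-dien-1-one F10. Ionic deoxygenation of the benzofuranyl carbinol (Et3SiH, CF3CO2H, CH2Cl2, −20 °C) gives 28.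

**Further compounds**

F1 | step 8 | (1S)-4-[(tert-butyldimethylsilyl)oxy]-2,2-dimethoxy-1-(prop-2-yn-1-yl)cyclohex-3-en-1-ol | C#CC[C@@]1(O)CCC(O[Si](C)(C)C(C)(C)C)=CC1(OC)OC
F2 | step 8 | (1S)-4-[(tert-butyldimethylsilyl)oxy]-2,2-dimethoxy-1-(3-phenylprop-2-yn-1-yl)cyclohex-3-en-1-ol | O[C@]1(CC#Cc2ccccc2)CCC(O[Si](C)(C)C(C)(C)C)=CC1(OC)OC
F3 | step 13 | ethyl 2-[4-(benzyloxy)-3-methoxyphenoxy]-3-oxo-3-phenylpropanoate (racemic) | CCOC(=O)C(Oc1ccc(OCc2ccccc2)c(OC)c1)C(=O)c1ccccc1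
F4 | step 13 | ethyl 5-hydroxy-6-methoxy-3-phenyl-1-benzofuran-2-carboxylate | CCOC(=O)c1oc2cc(OC)c(O)cc2c1-c1ccccc1
F5 | step 13 | ethyl 5-[(tert-butyldimethylsilyl)oxy]-6-methoxy-3-phenyl-1-benzofuran-2-carboxylate | CCOC(=O)c1oc2cc(OC)c(O[Si](C)(C)C(C)(C)C)cc2c1-c1ccccc1
F6 | step 13 | {5-[(tert-butyldimethylsilyl)oxy]-6-methoxy-3-phenyl-1-benzofuran-2-yl}methanol | OCc1oc2cc(OC)c(O[Si](C)(C)C(C)(C)C)cc2c1-c1ccccc1
F7 | step 15 | (4R)-3,4-dimethoxy-6-(phenylselanyl)-4-(3-phenylprop-2-yn-1-yl)cyclohex-2-en-1-one (C6 epimers) | CO[C@]1(CC#Cc2ccccc2)CC([Se]c2ccccc2)C(=O)C=C1OC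
F8 | step 15 | 5-[(tert-butyldimethylsilyl)oxy]-6-methoxy-3-phenyl-1-benzofuran-2-carbaldehyde | O=Cc1oc2cc(OC)c(O[Si](C)(C)C(C)(C)C)cc2c1-c1ccccc1
F9 | step 15 | (4R)-6-[{5-[(tert-butyldimethylsilyl)oxy]-6-methoxy-3-phenyl-1-benzofuran-2-yl}(hydroxy)methyl]-3,4-dimethoxy-6-(phenylselanyl)-4-(3-phenylprop-2-yn-1-yl)cyclohex-2-en-1-one (diastereomer mixture) | CO[C@]1(CC#Cc2ccccc2)CC([Se]c2ccccc2)(C(O)c2oc3cc(OC)c(O[Si](C)(C)C(C)(C)C)cc3c2-c2ccccc2)C(=O)C=C1OC
F10 | step 15 | (4R)-2-[{5-[(tert-butyldimethylsilyl)oxy]-6-methoxy-3-phenyl-1-benzofuran-2-yl}(hydroxy)methyl]-4,5-dimethoxy-4-(3-phenylprop-2-yn-1-yl)cyclohexa-2,5-dien-1-one (carbinol epimers) | CO[C@]1(CC#Cc2ccccc2)C=C(C(O)c2oc3cc(OC)c(O[Si](C)(C)C(C)(C)C)cc3c2-c2ccccc2)C(=O)C=C1OC
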